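Retrosynthesis: after desilylation, the C10′ methyl is traced back to a formyl group and the C5′ isopropenyl to an acetyl group; the cyclohexene is then cut at C5′–C6′ and C9′–C10′.
Enabling feature: ring C5′–C10′ has its alkene at C7′=C8′ (methyl on C8′) and carries the C9′ chain, the C10′ methyl and the C5′ isopropenyl on one face. This is the pattern of an endo [4+2] adduct of an (E)-1-alkyl-2-methylbutadiene (C6′–C9′) with a Z ene-dicarbonyl (C5′, C10′).
Diene: cut at C12–C9′ (Negishi coupling) into a C12 iodide made from sclareolide and (E)-1-iodo-2-methylbuta-1,3-diene; the dienophile comes from oxidative opening of a 2-methyl-4-alkylfuran.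
Forward order: rings A and B come with sclareolide; C3 is hydroxylated, the lactone becomes the C8 exocyclic alkene and the C12 iodide, the diene is attached, the cyclohexene closes in step 14, then CHO to CH3, acetyl to isopropenyl and desilylation.
Stereochemistry: C5, C9, C10 from sclareolide; C3 from enzymatic hydroxylation; C5′, C9′, C10′ from step 14 (relative: Z dienophile, E diene, endo topology; absolute: chiral boron catalyst).

Key step: step 14

Locants: labdane numbering for the decalin half (C1–C10, C11 and C12 on C9, C17 = exocyclic CH2 on C8); primed locants C5′–C10′ for the cyclohexene.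
Assumption: 5-methylfuran-3-carbaldehyde (16) is taken as a catalogue compound; 3β-hydroxysclareolide is not, so it is made in step 1 by the established biocatalytic C3 hydroxylation.

Step 1
Reactants: 1 (+)-sclareolide
Product: 2 3β-hydroxysclareolide
Conditions: P450BM3 variant engineered for C3 oxidation of sclareolide (E. coli lysate), NADP+ (catalytic), phosphite dehydrogenase, Na2HPO3, air, K2HPO4/KH2PO4 buffer pH 8.0, 25 °C
Reagents that add atoms: dioxygen, O=O
Why: Enzymatic C–H hydroxylation by an engineered P450BM3 monooxygenase is established for sclareolide at C3, the enzyme pocket presenting the equatorial 3β hydrogen of ring A to the iron-oxo species so that oxygen rebound with retention sets the 3S carbinol.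

Step 2
Reactants: 2 3β-hydroxysclareolide
Product: 3 3β-(tert-butyldimethylsilyloxy)sclareolide
Conditions: TBSOTf, 2,6-lutidine, CH2Cl2, 0 °C
Reagents that add atoms: tert-butyldimethylsilyl triflate, CC(C)(C)[Si](C)(C)OS(=O)(=O)C(F)(F)F
Why: Silyl ether formation with the silyl triflate should cap the hindered equatorial C3 alcohol next to the gem-dimethyl group while the lactone stays inert.

Step 3
Reactants: 3 3β-(tert-butyldimethylsilyloxy)sclareolide
Product: 4 hydroxy Weinreb amide (3β-TBSO-8α-hydroxy-N-methoxy-N-methyl-13,14,15,16-tetranorlabdan-12-amide)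
Conditions: MeNH(OMe)·HCl, AlMe3, CH2Cl2, 0 → 25 °C
Reagents that add atoms: N,O-dimethylhydroxylamine hydrochloride, CNOC.Cl
Why: Aluminium amide aminolysis of the lactone (Weinreb amide formation) should open the ring at the acyl carbon and free the 8α tertiary alcohol without touching any stereocentre.

Step 4
Reactants: 4 hydroxy Weinreb amide
Product: 5 exocyclic alkene Weinreb amide (3β-TBSO-N-methoxy-N-methyl-13,14,15,16-tetranorlabd-8(17)-en-12-amide)
Conditions: SOCl2, pyridine, CH2Cl2, −78 °C
Reagents that add atoms: none
Why: Chlorosulfite formation and pyridine-mediated elimination of the equatorial 8α alcohol at low temperature should remove a proton from the C8 methyl group (no anti hydrogen at C9, and the methyl hydrogens are the most accessible), the dehydration mode known for this hydroxy amide series.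

Step 5
Reactants: 5 exocyclic alkene Weinreb amide
Product: 7 C12 primary alcohol (3β-TBSO-13,14,15,16-tetranorlabd-8(17)-en-12-ol), via C12 aldehyde 6 (not isolated)
Conditions: i-Bu2AlH, CH2Cl2, −78 °C; then MeOH, NaBH4, −78 → 0 °C
Reagents that add atoms: none
Why: Hydride reduction of the Weinreb amide stops at the chelated tetrahedral aluminate, which collapses to the aldehyde on methanol quench and is then reduced by NaBH4 in the same flask.

Step 6
Reactants: 7 C12 primary alcohol
Product: 8 C12 iodide (12-iodo-3β-TBSO-13,14,15,16-tetranorlabd-8(17)-ene)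
Conditions: I2, PPh3, imidazole, CH2Cl2, 0 → 25 °C
Reagents that add atoms: iodine, II
Why: Appel-type iodination through the alkoxyphosphonium iodide should proceed by SN2 displacement at the unhindered primary C12 and leave the exocyclic alkene and silyl ether alone.

Step 7
Reactants: 9 propargyl alcohol
Product: 11 (E)-3-iodo-2-methylprop-2-en-1-ol, via alkenylalane 10 (not isolated)
Conditions: AlMe3, Cp2ZrCl2 (25 mol %), CH2Cl2, 0 → 25 °C; then I2, THF, −30 → 0 °C
Reagents that add atoms: trimethylaluminium, C[Al](C)C; iodine, II
Why: Zirconium-catalysed syn carboalumination (Negishi carboalumination) puts methyl on the internal and aluminium on the terminal alkyne carbon, and iodinolysis of the C–Al bond with retention fixes the E alkenyl iodide.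

Step 8
Reactants: 11 (E)-3-iodo-2-methylprop-2-en-1-ol
Product: 12 (E)-3-iodo-2-methylprop-2-enal
Conditions: MnO2, CH2Cl2, 25 °C
Reagents that add atoms: none
Why: Allylic alcohol oxidation on MnO2 is neutral and should not isomerise the iodoalkene.

Step 9
Reactants: 12 (E)-3-iodo-2-methylprop-2-enal
Product: 13 (E)-1-iodo-2-methylbuta-1,3-diene
Conditions: Ph3PCH3Br, NaN(SiMe3)2, THF, −78 → 0 °C; kept as a cold ethereal solution
Reagents that add atoms: methyltriphenylphosphonium bromide, C[P+](c1ccccc1)(c1ccccc1)c1ccccc1.[Br-]
Why: Wittig methylenation of the enal builds the terminal vinyl group without touching the iodoalkene geometry, the volatile diene being carried on in solution.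

Step 10
Reactants: 8 C12 iodide; 13 (E)-1-iodo-2-methylbuta-1,3-diene
Product: 15 sclareolide-derived (E)-diene (8 with iodine replaced by the (1E)-2-methylbuta-1,3-dien-1-yl group), via alkylzinc iodide 14 (not isolated)
Conditions: Zn dust (activated), LiCl, THF, 40 °C; then 13, Pd(PPh3)4 (5 mol %), THF, 25 °C
Reagents that add atoms: none
Why: LiCl-assisted zinc insertion into the primary iodide gives an alkylzinc that should undergo Negishi coupling with the alkenyl iodide at zerovalent palladium with retention of the E geometry, reductive elimination outrunning β-hydride loss for a primary alkyl–alkenyl pair.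

Step 11
Reactants: 16 5-methylfuran-3-carbaldehyde
Product: 17 methyl (E)-3-(5-methylfuran-3-yl)acrylate
Conditions: Ph3P=CHCO2Me, CH2Cl2, 25 °C
Reagents that add atoms: methyl (triphenylphosphoranylidene)acetate, COC(=O)C=P(c1ccccc1)(c1ccccc1)c1ccccc1
Why: Wittig olefination with the stabilised ylide adds the three-carbon ester arm, the alkene geometry being irrelevant because it is removed in the next step.

Step 12
Reactants: 17 methyl (E)-3-(5-methylfuran-3-yl)acrylate
Product: 18 methyl 3-(5-methylfuran-3-yl)propanoate
Conditions: Mg turnings, MeOH, 0 → 25 °C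
Reagents that add atoms: none
Why: Dissolving-metal conjugate reduction by electron transfer to the heteroaryl-conjugated enoate should saturate only the acrylate alkene and spare the furan and the methyl ester.

Step 13
Reactants: 18 methyl 3-(5-methylfuran-3-yl)propanoate
Product: 19 methyl (Z)-4-formyl-6-oxohept-4-enoate
Conditions: dimethyldioxirane (1.05 equiv, acetone solution), acetone, −78 → −20 °C; concentrated cold and used at once
Reagents that add atoms: dimethyldioxirane, CC1(C)OO1
Why: Furan oxidation by epoxidation and electrocyclic opening of the furan epoxide should deliver the ene-dicarbonyl with the cis geometry inherited from the ring, under neutral conditions with acetone as the only coproduct so that Z to E isomerisation is not triggered.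

Step 14
Reactants: 15 sclareolide-derived (E)-diene; 19 methyl (Z)-4-formyl-6-oxohept-4-enoate
Product: 20 formyl acetyl cyclohexene adduct (C5′ acetyl, C9′ side chain and C10′ formyl all cis; C10′ also bears CH2CH2CO2Me; alkene C7′=C8′)
Conditions: oxazaborolidinium triflimide from (R)-3,3-diphenyl-1-(2-methylphenyl)tetrahydro-1H,3H-pyrrolo[1,2-c][1,3,2]oxazaborole and HN(SO2CF3)2 (20 mol %), 19 (1.5 equiv), CH2Cl2, −78 → −40 °C; Et3N quench
Reagents that add atoms: none
Why: The cationic boron centre binds the formyl oxygen of 19 (formyl C–H···O contact with the ring oxygen, s-trans enal), which makes C5′ the electrophilic terminus, so the unsubstituted diene carbon C6′ of 15 bonds to C5′ ahead of C9′–C10′ in a concerted asynchronous intermolecular [4+2]; the closest known reaction type is the oxazaborolidinium-catalysed Diels–Alder reaction of α-substituted enals. The cyclohexene C5′–C10′ closes in this single suprafacial–suprafacial event through a six-membered transition state that forms both σ bonds. The cis relation of acetyl (C5′) and formyl (C10′) is carried over from the Z alkene of 19, and the C9′ chain lands cis to both because the E-configured diene terminus meets a dienophile whose two carbonyl groups lie endo while the propanoate arm is exo. The sense of the three new centres relative to the decalin is set by the catalyst alone, the decalin centres being too remote: in the binding model the body of the (R)-catalyst covers the C10′-Re face, so the diene should add to the C10′-Si/C5′-Re face as required, and the antipodal catalyst is equally available should the model prove reversed for this dienophile. The step needs ortho-type regiochemistry (aldehyde-selective activation plus the usual preference of 1,2-dialkylbutadienes to bond through the unsubstituted terminus), endo topology (both carbonyls on one side of the alkene), face control (catalyst), and survival of the Z alkene and the C8 exocyclic methylene (low temperature, dienophile in excess, amine quench).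

Step 15
Reactants: 20 formyl acetyl cyclohexene adduct
Product: 21 aldehyde tosylhydrazone (C10′–CH=N–NHTs, acetyl intact)
Conditions: TsNHNH2 (1.05 equiv), THF, 0 → 25 °C
Reagents that add atoms: p-toluenesulfonohydrazide, Cc1ccc(cc1)S(=O)(=O)NN
Why: Hydrazone condensation is much faster at an aldehyde than at the flanked methyl ketone, and masking the formyl group first also removes the acceptor for an intramolecular aldol reaction of the acetyl group.

Step 16
Reactants: 21 aldehyde tosylhydrazone
Product: 22 isopropenyl tosylhydrazone
Conditions: Ph3PCH3Br, NaN(SiMe3)2 (ylide 3.5 equiv), THF, 0 → 25 °C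
Reagents that add atoms: methyltriphenylphosphonium bromide, C[P+](c1ccccc1)(c1ccccc1)c1ccccc1.[Br-]
Why: Wittig methylenation of the methyl ketone should proceed after the first equivalent of ylide has turned the hydrazone N–H into its unreactive anion, the bulky salt-free ylide adding to the carbonyl faster than it removes the hindered C5′ hydrogen so that C5′ keeps its configuration.

Step 17
Reactants: 22 isopropenyl tosylhydrazone
Product: 24 O-TBS methyl lansiolate, via N-boryl sulfonylhydrazine 23 (not isolated)
Conditions: catecholborane, CHCl3, 0 → 25 °C; then NaOAc·3H2O, 60 °C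
Reagents that add atoms: none
Why: Hydride reduction of the tosylhydrazone (a mild Wolff–Kishner-type deoxygenation) hydroborates the C=N bond, and acetate-induced loss of sulfinate gives an alkyldiazene that expels N2 to leave the C10′ methyl group, the neopentyl position offering no β-hydrogen or allylic path for side reactions.

Step 18
Reactants: 24 O-TBS methyl lansiolate
Product: 25 methyl lansiolate
Conditions: HF·pyridine, pyridine, THF, 0 → 25 °C
Reagents that add atoms: none
Why: Fluoride-driven desilylation under pyridine buffering should free the 3β alcohol without hydrolysing the methyl ester or isomerising the 1,1-disubstituted alkenes.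

Compound list
1 | (+)-sclareolide | C[C@]12CCCC([C@@H]1CC[C@@]3([C@@H]2CC(=O)O3)C)(C)C | starting material
2 | 3β-hydroxysclareolide | O=C1C[C@H]2[C@](C)(O1)CC[C@H]3C(C)(C)[C@@H](O)CC[C@]23C | intermediate
3 | 3β-(tert-butyldimethylsilyloxy)sclareolide | O=C1C[C@H]2[C@](C)(O1)CC[C@H]3C(C)(C)[C@@H](O[Si](C)(C)C(C)(C)C)CC[C@]23C | intermediate
4 | hydroxy Weinreb amide (3β-TBSO, 8α-OH, C12 N-methoxy-N-methylamide) | CON(C)C(=O)C[C@H]1[C@](C)(O)CC[C@H]2C(C)(C)[C@@H](O[Si](C)(C)C(C)(C)C)CC[C@]12C | intermediate
5 | exocyclic alkene Weinreb amide (3β-TBSO, 8(17)-ene) | CON(C)C(=O)C[C@H]1C(=C)CC[C@H]2C(C)(C)[C@@H](O[Si](C)(C)C(C)(C)C)CC[C@]12C | intermediate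
6 | C12 aldehyde (3β-TBSO, 8(17)-ene), not isolated | O=CC[C@H]1C(=C)CC[C@H]2C(C)(C)[C@@H](O[Si](C)(C)C(C)(C)C)CC[C@]12C | intermediate
7 | C12 primary alcohol (3β-TBSO, 8(17)-ene) | OCC[C@H]1C(=C)CC[C@H]2C(C)(C)[C@@H](O[Si](C)(C)C(C)(C)C)CC[C@]12C | intermediate
8 | C12 iodide (3β-TBSO, 8(17)-ene) | ICC[C@H]1C(=C)CC[C@H]2C(C)(C)[C@@H](O[Si](C)(C)C(C)(C)C)CC[C@]12C | intermediate
9 | propargyl alcohol | C#CCO | starting material
10 | (E)-alkenylalane, dimethylaluminium alkoxide form, not isolated | C[Al](C)/C=C(\C)CO[Al](C)C | intermediate
11 | (E)-3-iodo-2-methylprop-2-en-1-ol | OC/C(C)=C/I | intermediate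
12 | (E)-3-iodo-2-methylprop-2-enal | O=C/C(C)=C/I | intermediate
13 | (E)-1-iodo-2-methylbuta-1,3-diene | C=C/C(C)=C/I | intermediate
14 | C12 alkylzinc iodide, not isolated | I[Zn]CC[C@H]1C(=C)CC[C@H]2C(C)(C)[C@@H](O[Si](C)(C)C(C)(C)C)CC[C@]12C | intermediate
15 | sclareolide-derived (E)-1-alkyl-2-methylbutadiene (3β-TBSO) | C=C/C(C)=C/CC[C@H]1C(=C)CC[C@H]2C(C)(C)[C@@H](O[Si](C)(C)C(C)(C)C)CC[C@]12C | intermediate
16 | 5-methylfuran-3-carbaldehyde | Cc1cc(C=O)co1 | starting material
17 | methyl (E)-3-(5-methylfuran-3-yl)acrylate | COC(=O)/C=C/c1coc(C)c1 | intermediate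
18 | methyl 3-(5-methylfuran-3-yl)propanoate | COC(=O)CCc1coc(C)c1 | intermediate
19 | methyl (Z)-4-formyl-6-oxohept-4-enoate | CC(=O)/C=C(/CCC(=O)OC)C=O | intermediate
20 | formyl acetyl cyclohexene adduct (all-cis C5′ acetyl, C9′ chain, C10′ formyl; 3β-TBSO) | CC(=O)[C@@H]1CC=C(C)[C@H](CC[C@H]2C(=C)CC[C@H]3C(C)(C)[C@@H](O[Si](C)(C)C(C)(C)C)CC[C@]23C)[C@@]1(C=O)CCC(=O)OC | intermediate
21 | aldehyde (E)-tosylhydrazone of 20 | CC(=O)[C@@H]1CC=C(C)[C@H](CC[C@H]2C(=C)CC[C@H]3C(C)(C)[C@@H](O[Si](C)(C)C(C)(C)C)CC[C@]23C)[C@@]1(/C=N/NS(=O)(=O)c4ccc(C)cc4)CCC(=O)OC | intermediate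
22 | isopropenyl tosylhydrazone | C=C(C)[C@@H]1CC=C(C)[C@H](CC[C@H]2C(=C)CC[C@H]3C(C)(C)[C@@H](O[Si](C)(C)C(C)(C)C)CC[C@]23C)[C@@]1(/C=N/NS(=O)(=O)c4ccc(C)cc4)CCC(=O)OC | intermediate
23 | N-(1,3,2-benzodioxaborol-2-yl) sulfonylhydrazine, not isolated | C=C(C)[C@@H]1CC=C(C)[C@H](CC[C@H]2C(=C)CC[C@H]3C(C)(C)[C@@H](O[Si](C)(C)C(C)(C)C)CC[C@]23C)[C@@]1(CN(B4Oc5ccccc5O4)NS(=O)(=O)c6ccc(C)cc6)CCC(=O)OC | intermediate
24 | O-TBS methyl lansiolate | C=C(C)[C@@H]1CC=C(C)[C@H](CC[C@H]2C(=C)CC[C@H]3C(C)(C)[C@@H](O[Si](C)(C)C(C)(C)C)CC[C@]23C)[C@@]1(C)CCC(=O)OC | intermediate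
25 | methyl lansiolate | C=C(C)[C@@H]1CC=C(C)[C@H](CC[C@H]2C(=C)CC[C@H]3C(C)(C)[C@@H](O)CC[C@]23C)[C@@]1(C)CCC(=O)OC | target

Total step count: 18. Longest linear sequence: 12 steps (1–6, 10, 14–18); side branches are steps 7–9 and 11–13.

Steps most likely to fail

Step 14. Facial or endo discrimination may be insufficient for this β-acyl enal, or the strongly acidic boron cation may isomerise the Z alkene of 19 or start an ene reaction at the C8 exocyclic methylene. The fallback replaces catalyst control by auxiliary control and sets out from 19 (with 15), returning at 20. Compound 19 is acetalised selectively at the aldehyde with anti-2,4-bis(trimethylsilyloxy)pentane (one enantiomer) and catalytic TMSOTf at −78 °C to give methyl (Z)-4-(trans-4,6-dimethyl-1,3-dioxan-2-yl)-6-oxohept-4-enoate F1. The same promoter ionises the acetal to a tethered oxocarbenium dienophile, which adds diene 15 in an ionic Diels–Alder reaction with the same regiochemistry and endo topology; the face is chosen by the dioxane methyl groups, and re-closure gives the dioxane acetal of the adduct F2. PPTS in wet acetone then releases 20. The diol antipode that furnishes 20 would be fixed in a model run.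

Step 13. The free Z keto-enal may isomerise to the E isomer or oligomerise while it is generated and concentrated. The fallback stores the dienophile in a masked, isolable form and sets out from 18, returning at 19. Oxidative 1,4-dimethoxylation of the furan (NBS, MeOH, NaHCO3, −40 °C) gives methyl 3-(2,5-dimethoxy-5-methyl-2,5-dihydrofuran-3-yl)propanoate F3 as a diastereomer mixture. It is hydrolysed with dilute aqueous acid in acetone at 0 °C immediately before step 14, unmasking the cis ene-dicarbonyl 19 from the ring.

Step 15. The sulfonylhydrazone N–H may close onto the cis acetyl group, or both carbonyls may condense, which would block the methylenation. The fallback differentiates the carbonyls through sulfur instead of nitrogen and sets out from 20, returning at 24. Aldehyde-selective thioacetalisation (ethane-1,2-dithiol, Zn(OTf)2, CH2Cl2, 0 °C) gives the 1,3-dithiolane of the adduct F4. Wittig methylenation of the remaining ketone gives the isopropenyl dithiolane F5, and radical desulfurisation (Bu3SnH, AIBN, toluene, 110 °C) converts the dithiolane carbon into the C10′ methyl group of 24.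

Further compounds
F1 | step 14 | methyl (Z)-4-(trans-4,6-dimethyl-1,3-dioxan-2-yl)-6-oxohept-4-enoate (configuration of the dioxane not encoded in the SMILES of F1 and F2) | CC(=O)/C=C(/CCC(=O)OC)C1OC(C)CC(C)O1
F2 | step 14 | trans-4,6-dimethyl-1,3-dioxane acetal of adduct 20 | CC(=O)[C@@H]1CC=C(C)[C@H](CC[C@H]2C(=C)CC[C@H]3C(C)(C)[C@@H](O[Si](C)(C)C(C)(C)C)CC[C@]23C)[C@@]1(C4OC(C)CC(C)O4)CCC(=O)OC
F3 | step 13 | methyl 3-(2,5-dimethoxy-5-methyl-2,5-dihydrofuran-3-yl)propanoate | COC1OC(C)(OC)C=C1CCC(=O)OC
F4 | step 15 | 1,3-dithiolane of adduct 20 (at the former formyl carbon) | CC(=O)[C@@H]1CC=C(C)[C@H](CC[C@H]2C(=C)CC[C@H]3C(C)(C)[C@@H](O[Si](C)(C)C(C)(C)C)CC[C@]23C)[C@@]1(C4SCCS4)CCC(=O)OC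
F5 | step 15 | isopropenyl 1,3-dithiolane | C=C(C)[C@@H]1CC=C(C)[C@H](CC[C@H]2C(=C)CC[C@H]3C(C)(C)[C@@H](O[Si](C)(C)C(C)(C)C)CC[C@]23C)[C@@]1(C4SCCS4)CCC(=O)OC
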